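(The constants used here are assumed; the result is computed.)

3 questions stood before me: the state of the flask at the end, and how much D.L and X it then held.

    D + L ⇌ D.L (K1 = 16.3 L mol⁻¹, k1 = 1.62 L mol⁻¹ h⁻¹)
    D + L ⇌ X (K2 = 369 L mol⁻¹, k2 = 0.535 L mol⁻¹ h⁻¹)
    D.L + J ⇌ X + J, rate k3*[J]*[D.L] forward; the back reaction follows from the equilibrium constant (k3 = 10.7 L mol⁻¹ h⁻¹)
    L + Z → J + E (k4 = 0.191 L mol⁻¹ h⁻¹)

D 0.10 M; L 0.150 M; Z 5.0 mM; time 15 d

* which holds at 15 d: what has brought the reaction to rest, or that it has not come to rest (no working catalyst is left / L has run out first / it is still moving / all of D has reacted / forward and back rates have come level)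
* amount of D.L at 15 d, in percent of the D charged
* amount of X at 15 d, in percent of the D charged

The first two steps each bind one D to one L, so I lumped them. The hold constant H, the sum of their equilibrium constants, 385 L mol⁻¹, multiplied by free L, gives bound D per free D at rest. The third step joins D.L and X over J at the ratio of those same constants, so it adds no new rest. But the last step takes one L per Z, so I booked the whole Z charge against L. D was the limiting reagent, so with every D bound, L would stand at 0.0450 M. H at that L left 5.45% of D free, which returned L to 0.0505 M. A second pass gave 4.89% free, so 4.02% D.L and 91.1% X.

But that holds only if the time suffices. I replaced the falling L by this low value, which gave the forward rate of the second step a time constant of 1.54 d, and the run lasted ten times that. The last step got 4.32 d, by which I reckoned 3.11% of Z left, so I expected D, D.L and X to be at rest.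

The forecast gave forward and back rates have come level, with 4% D.L and 91% X, since “D, D.L and X settle at equilibrium”.

The simulation gave forward and back rates have come level, with 4.02% D.L and 91.1% X. The largest change of a share over the second half of the time was 0.08 percentage points, with L at 33% of its charge. H times that L is 19.3 bound D per free D, which makes free D 4.93%, and the flask held 4.93%. In the neighbour charged with 0.060 M of L, with 63.7% of its Z still unused, L stood at 5.23% of its charge. H then gives 1.21 bound D per free D, so 45.3% free, and that neighbour held 45.0% of its D free.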